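All runs were computed with made-up constants; noise was put on by code.

At early times I work with the fraction left and not the fraction made.

| setting | blue | green | ochre | flask |
|---|---|---|---|---|
| Q | 0.10 M | 0.10 M | 0.20 M | 0.10 M |
| G | 0.10 M | 0.10 M | 0.10 M | 0.100 M |
| D | 3.5 mM | 5.5 mM | 2.5 mM | 2.5 mM |
| remark | run made earlier | run made earlier | run made earlier |  |
| time |  |  |  | 8.0 h |

| run | time / h | E / % | Z / % |
|---|---|---|---|
| blue | 0.500 | 48.1 | 27.1 |
| blue | 1.50 | 50.0 | 37.5 |
| blue | 3.00 | 49.6 | 38.0 |
| blue | 5.00 | 49.8 | 37.0 |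
| blue | 6.00 | 50.4 | 36.5 |
| green | 0.500 | 49.1 | 33.9 |
| green | 1.50 | 49.9 | 41.9 |
| green | 3.00 | 50.6 | 41.1 |
| green | 5.00 | 49.8 | 40.4 |
| green | 6.00 | 50.0 | 38.8 |
| ochre | 1.33 | 33.1 | 36.4 |
| ochre | 2.50 | 33.1 | 38.7 |
| ochre | 4.00 | 33.6 | 38.1 |
| ochre | 5.00 | 33.9 | 37.9 |
| ochre | 6.00 | 33.9 | 36.5 |

(readings scatter by 0.3 percentage points)

* share of E in E plus Z at 40 s
* share of E in E plus Z at 20 min
* share of E in E plus Z at 8.0 h
* which of E and Z there is more of at 8.0 h

- the analysis behind the earlier runs scatters by 0.3 percentage points, standard deviation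

E in the blue run levels off at the G charged, so at 0.500 h the fraction of G left reads 3.80 %. Taking Z as my measure of Q spent, the fraction of Q left in that run reads 45.8 %. I take cD as constant, so in my reckoning each substrate decays pseudo-first-order and has a half-life. Taking rates in proportion to cD, these readings give for the flask a half-life of G of 0.148 h and of Q of 0.621 h. The green run, scaled to the flask in the same way, gives 0.673 h for Q. What I carry is the half-life of Q over the half-life of G, the selectivity factor S = 4.19. The later fall of Z in the blue run reads as a half-life of 51.6 h, far longer than that of Q, so I keep it out of the early reckoning.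

In my reckoning each product is its charge times one minus the fraction left. My reckoning therefore gives a share of E of 80.4 % at 40 s and 71.8 % at 20 min; for 8.0 h I offer no number.

The forecast differs early, with 92 % at 40 s, on the ground “almost all E if Z is sequential, less if parallel”, and 77 % at 20 min; at 8.0 h it gives 59.5 % with E ahead.

The flask gives 78.5 %, 71.3 % and 60.4 %, with E at 50.1 % and Z at 32.9 %.

    Q ⇌ G (K = 0.580, k = 2.50 × 10⁻⁶ /s)
    Q + D → D + Z (k = 0.140 /M/s)
    D + G → D + E (k = 0.520 /M/s)
    Z → L (k = 4.70 × 10⁻⁶ /s)
    Q + Z → J (k = 0.00130 /M/s)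

A neighbouring flask, charged with 0.040 M of Q and otherwise like this one, keeps both half-lives in my reckoning, so S stays 4.19, and the smaller charge of Q weighs less against G. At 40 s the reckoning gives 91.1 %, and that flask gives 90.1 %. At 20 min the reckoning gives 86.4 %, and that flask gives 85.5 %.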